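The chain is numbered C1 (CHBr) to C8 (CH2Cl), with methyls C9 on C7 and C10 on C3. On the oxolane ring (O, C3–C6) the side-chain carbons C2 and C7 are cis, so one extra bond from C2 to C8 converts the target into an 8-oxabicyclo[3.2.1]octan-3-one. A (4+3) cycloaddition of 3-chloro-2-methylfuran with the oxazolidinone-substituted oxyallyl cation, made from the N-allenyl oxazolidinone and dimethyldioxirane, builds this bicycle in one operation: it forms C2–C3 and C6–C7, fixes both ring junction stereocentres and brings in the ring chlorine. The cage then controls C4 and C7, and a Baeyer–Villiger oxidation cuts C2–C8.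

Key step: step 5

Remark: the atom labels C1–C10 above are used in the Why lines; bicyclic intermediates carry their own ring numbers in their names.
Remark: a trial settles which enantiomer of the bis(oxazoline) gives the bridgehead sense drawn for 14.
Remark: dimethyldioxirane 11 is not bought but distilled as an acetone solution from acetone and KHSO5 and titrated before use.

Step 1
Reactants: 1 3-bromofuran
Product: 3 3-bromo-2-methylfuran, via (3-bromofuran-2-yl)lithium 2 (not isolated)
Conditions: LiN(i-Pr)2, THF, −78 °C; MeI, −78 °C → rt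
Reagents that add atoms: iodomethane, CI
Why: Directed lithiation: bromine acidifies the neighbouring α-hydrogen of the furan, so the amide base metalates C2 without bromine–lithium exchange at −78 °C, and the furyllithium is alkylated by SN2 attack on iodomethane.

Step 2
Reactants: 3 3-bromo-2-methylfuran
Product: 5 3-chloro-2-methylfuran, via (2-methylfuran-3-yl)lithium 4 (not isolated)
Conditions: t-BuLi (2 equiv), Et2O, −78 °C; C2Cl6, −78 °C → rt; fractional distillation
Reagents that add atoms: hexachloroethane, ClC(Cl)(Cl)C(Cl)(Cl)Cl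
Why: Bromine–lithium exchange with t-BuLi followed by electrophilic chlorination of the 3-furyllithium with hexachloroethane; the 2-methyl group blocks the α-position to which 3-lithiofurans otherwise drift, and the low temperature holds the anion in place.

Step 3
Reactants: 6 1,3-oxazolidin-2-one, 7 3-bromoprop-1-yne (propargyl bromide)
Product: 9 3-(prop-2-yn-1-yl)-1,3-oxazolidin-2-one, via sodium 2-oxo-1,3-oxazolidin-3-ide 8 (not isolated)
Conditions: NaH, THF, 0 °C; then 7, 0 °C → rt
Reagents that add atoms: none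
Why: N-Alkylation of a carbamate anion by SN2 displacement on a primary propargylic bromide.

Step 4
Reactants: 9 3-(prop-2-yn-1-yl)-1,3-oxazolidin-2-one
Product: 10 3-(propa-1,2-dien-1-yl)-1,3-oxazolidin-2-one
Conditions: KOt-Bu (20 mol%), THF, rt
Reagents that add atoms: none
Why: Base-catalysed propargyl-to-allenyl isomerisation, which a substoichiometric amount of alkoxide stops at the nitrogen-conjugated allenamide before further migration to the ynamide.

Step 5
Reactants: 5 3-chloro-2-methylfuran, 10 3-(propa-1,2-dien-1-yl)-1,3-oxazolidin-2-one, 11 dimethyldioxirane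
Product: 14 (1S,2S,5R)-7-chloro-1-methyl-2-(2-oxo-1,3-oxazolidin-3-yl)-8-oxabicyclo[3.2.1]oct-6-en-3-one, via allene oxide 12 (not isolated), via oxyallyl cation 13 (not isolated)
Conditions: Cu(OTf)2 (25 mol%), Ph-BOX [2,2′-isopropylidenebis(4-phenyl-2-oxazoline)] (32 mol%, the enantiomer that gives 14), AgSbF6 (60 mol%), 4 Å molecular sieves, 5 (3 equiv), CH2Cl2, −78 °C; 11 in acetone by syringe pump
Reagents that add atoms: dimethyldioxirane (11), CC1(C)OO1
Why: Dimethyldioxirane epoxidises the nitrogen-bearing double bond of 10, and allene oxide 12 opens to the amide-stabilised oxyallyl cation 13, which divalent copper holds in a chelate between the oxyallyl oxygen and the carbamate carbonyl inside the chiral bis(oxazoline) pocket. The closest known reaction type is the (4+3) cycloaddition of allenamide-derived, nitrogen-stabilised oxyallyl cations with furans, known also under Cu(OTf)2–bis(oxazoline) catalysis and applied here to a halogenated furan. The seven-membered carbocycle closes as a stepwise cycloaddition: the unsubstituted oxyallyl terminus (C7) bonds first to the free α-carbon of the furan (C6), and the nitrogen-bearing copper enolate carbon (C2) then collapses onto the methyl-substituted oxocarbenium carbon (C3). Both bridgeheads (C3 and C6) are created cis because the two bonds form on one face of the furan, and their absolute sense is chosen by the ligand. The nitrogen-bearing centre follows from the compact endo approach and does not matter, since C2 is made planar later. The step needs head-to-head regiochemistry, which the higher nucleophilicity and lower hindrance of the unsubstituted α-carbon of 5 should provide, and chemoselective oxidation of 10 beside the furan, which slow addition of the oxidant at −78 °C to the more electron-rich enamide should secure.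

Step 6
Reactants: 14 (1S,2S,5R)-7-chloro-1-methyl-2-(2-oxo-1,3-oxazolidin-3-yl)-8-oxabicyclo[3.2.1]oct-6-en-3-one
Product: 15 (1S,2S,5R,7S)-7-chloro-1-methyl-2-(2-oxo-1,3-oxazolidin-3-yl)-8-oxabicyclo[3.2.1]octan-3-one
Conditions: KO2CN=NCO2K (excess, in portions), AcOH, MeOH, 0 °C → rt
Reagents that add atoms: none
Why: Diimide reduction: the concerted syn delivery of two hydrogens reaches the strained bridge alkene only from its exo face, the side of the oxygen bridge, so the chlorine is pushed endo (cis to both future arms, C4) and neither the C–Cl bond nor the ketone is touched.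

Step 7
Reactants: 15 (1S,2S,5R,7S)-7-chloro-1-methyl-2-(2-oxo-1,3-oxazolidin-3-yl)-8-oxabicyclo[3.2.1]octan-3-one
Product: 16 (1S,2S,5S,7S)-7-chloro-1-methyl-4-methylidene-2-(2-oxo-1,3-oxazolidin-3-yl)-8-oxabicyclo[3.2.1]octan-3-one
Conditions: (CH2O)n, i-Pr2NH·CF3CO2H, CF3CO2H (10 mol%), THF, reflux
Reagents that add atoms: formaldehyde (as paraformaldehyde), C=O
Why: α-Methylenation of a ketone with formaldehyde and an ammonium trifluoroacetate (Mannich/aldol condensation then elimination); only the methylene α-carbon (C7) can complete the elimination, the nitrogen-bearing α-carbon having a single hydrogen, so the site is fixed by constitution and the new carbon is C9.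

Step 8
Reactants: 16 (1S,2S,5S,7S)-7-chloro-1-methyl-4-methylidene-2-(2-oxo-1,3-oxazolidin-3-yl)-8-oxabicyclo[3.2.1]octan-3-one
Product: 18 (1S,2S,4S,5S,7S)-4-bromo-7-chloro-1,4-dimethyl-2-(2-oxo-1,3-oxazolidin-3-yl)-8-oxabicyclo[3.2.1]octan-3-one, via triethylsilyl enol ether 17 (not isolated)
Conditions: Et3SiH, RhCl(PPh3)3 (2 mol%), THF, 50 °C; then NBS, THF, −78 °C → 0 °C
Reagents that add atoms: N-bromosuccinimide, O=C1CCC(=O)N1Br
Why: Rhodium-catalysed 1,4-hydrosilylation of the s-cis enone gives the tetrasubstituted silyl enol ether with its double bond between C7 and C8 by necessity, and its electrophilic bromination with NBS takes place on the exo face away from the two-carbon bridge, so bromine ends axial and the methyl equatorial, which is the C6/C7 relation of the target.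

Step 9
Reactants: 18 (1S,2S,4S,5S,7S)-4-bromo-7-chloro-1,4-dimethyl-2-(2-oxo-1,3-oxazolidin-3-yl)-8-oxabicyclo[3.2.1]octan-3-one
Product: 19 (1S,2R,5S,6S,8S)-5-bromo-8-chloro-1,5-dimethyl-2-(2-oxo-1,3-oxazolidin-3-yl)-3,9-dioxabicyclo[4.2.1]nonan-4-one
Conditions: CF3CO3H [(CF3CO)2O, H2O2·urea], Na2HPO4, CH2Cl2, 0 °C → rt
Reagents that add atoms: trifluoroperacetic acid, O=C(OO)C(F)(F)F
Why: Baeyer–Villiger oxidation: in the peracid adduct the nitrogen-bearing carbon (C2) migrates with retention, while the fully substituted carbon is held back by its bromine, so oxygen enters between C8 and C2 and the lactone is an acyloxy aminal.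

Step 10
Reactants: 19 (1S,2R,5S,6S,8S)-5-bromo-8-chloro-1,5-dimethyl-2-(2-oxo-1,3-oxazolidin-3-yl)-3,9-dioxabicyclo[4.2.1]nonan-4-one
Product: 21 methyl (2S)-2-bromo-2-[(2S,4S,5S)-4-chloro-5-ethynyl-5-methyloxolan-2-yl]propanoate, via aldehyde ester 20 (not isolated)
Conditions: K2CO3, MeOH, 0 °C; then CH3C(O)C(N2)P(O)(OMe)2, 0 °C → rt
Reagents that add atoms: methanol, CO; dimethyl (1-diazo-2-oxopropyl)phosphonate, COP(=O)(OC)C(=[N+]=[N-])C(C)=O
Why: Transesterification of the lactone by methoxide frees a hemiaminal that falls apart to the aldehyde and oxazolidinone, and the aldehyde, which has no α-hydrogen, is converted in the same flask into the terminal alkyne by the Seyferth–Gilbert homologation in its Ohira–Bestmann form, the new carbon being C1.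

Step 11
Reactants: 21 methyl (2S)-2-bromo-2-[(2S,4S,5S)-4-chloro-5-ethynyl-5-methyloxolan-2-yl]propanoate
Product: 22 (2R)-2-bromo-2-[(2S,4S,5S)-4-chloro-5-ethynyl-5-methyloxolan-2-yl]propan-1-ol
Conditions: i-Bu2AlH (2.5 equiv), CH2Cl2, −78 → −20 °C; aq. potassium sodium tartrate
Reagents that add atoms: none
Why: Hydride reduction of the ester to the primary alcohol with i-Bu2AlH, in which the aluminium alkoxide is too weak a nucleophile to close an epoxide onto the tertiary bromide and the neutral tartrate work-up keeps it so (the descriptor at C7 changes only through the priority rules).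

Step 12
Reactants: 22 (2R)-2-bromo-2-[(2S,4S,5S)-4-chloro-5-ethynyl-5-methyloxolan-2-yl]propan-1-ol
Product: 24 (2S,3S,5S)-5-[(2S)-2-bromo-1-chloropropan-2-yl]-3-chloro-2-ethynyl-2-methyloxolane, via primary triflate 23 (not isolated)
Conditions: Tf2O, 2,6-lutidine, CH2Cl2, −78 °C; then Bu4NCl (5 equiv), −78 → 0 °C
Reagents that add atoms: tetrabutylammonium chloride, CCCC[N+](CCCC)(CCCC)CCCC.[Cl-]
Why: Sulfonate activation and SN2 displacement: the primary triflate meets a high concentration of unsolvated chloride at low temperature in a non-ionising solvent, conditions chosen so that direct substitution at C8 outruns ionisation and the tertiary C–Br bond at C7 keeps its configuration.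

Step 13
Reactants: 24 (2S,3S,5S)-5-[(2S)-2-bromo-1-chloropropan-2-yl]-3-chloro-2-ethynyl-2-methyloxolane
Product: 26 (2S,3S,5S)-5-[(2S)-2-bromo-1-chloropropan-2-yl]-2-[(E)-2-bromoethenyl]-3-chloro-2-methyloxolane, via alkenylzirconocene chloride 25 (not isolated)
Conditions: Cp2Zr(H)Cl (1.5 equiv), CH2Cl2, rt; then NBS, 0 °C
Reagents that add atoms: N-bromosuccinimide, O=C1CCC(=O)N1Br
Why: Hydrozirconation of the terminal alkyne (syn addition, zirconium at the terminal carbon) followed by bromodezirconation with retention gives the (E)-bromoalkene, a sequence that tolerates alkyl halides.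

Compound list
1 | 3-bromofuran | Brc1ccoc1 | starting material
2 | (3-bromofuran-2-yl)lithium | [Li]c1occc1Br | intermediate (not isolated)
3 | 3-bromo-2-methylfuran | Cc1occc1Br | intermediate
4 | (2-methylfuran-3-yl)lithium | [Li]c1ccoc1C | intermediate (not isolated)
5 | 3-chloro-2-methylfuran | Cc1occc1Cl | intermediate
6 | 1,3-oxazolidin-2-one | O=C1NCCO1 | starting material
7 | 3-bromoprop-1-yne (propargyl bromide) | C#CCBr | starting material
8 | sodium 2-oxo-1,3-oxazolidin-3-ide | [Na+].O=C1[N-]CCO1 | intermediate (not isolated)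
9 | 3-(prop-2-yn-1-yl)-1,3-oxazolidin-2-one | C#CCN1CCOC1=O | intermediate
10 | 3-(propa-1,2-dien-1-yl)-1,3-oxazolidin-2-one | C=C=CN1CCOC1=O | intermediate
11 | dimethyldioxirane (freshly prepared acetone solution) | CC1(C)OO1 | starting material
12 | 3-(3-methylideneoxiran-2-yl)-1,3-oxazolidin-2-one (allene oxide, transient) | C=C1OC1N1CCOC1=O | intermediate (not isolated)
13 | 2-oxido-1-(2-oxo-1,3-oxazolidin-3-yl)allyl cation (oxyallyl cation, copper-bound) | C=C([O-])C=[N+]1CCOC1=O | intermediate (not isolated)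
14 | (1S,2S,5R)-7-chloro-1-methyl-2-(2-oxo-1,3-oxazolidin-3-yl)-8-oxabicyclo[3.2.1]oct-6-en-3-one | O=C2C[C@@H]1C=C(Cl)[C@](C)([C@@H]2N3CCOC3=O)O1 | intermediate
15 | (1S,2S,5R,7S)-7-chloro-1-methyl-2-(2-oxo-1,3-oxazolidin-3-yl)-8-oxabicyclo[3.2.1]octan-3-one (chlorine endo) | O=C2C[C@@H]1C[C@H](Cl)[C@](C)([C@@H]2N3CCOC3=O)O1 | intermediate
16 | (1S,2S,5S,7S)-7-chloro-1-methyl-4-methylidene-2-(2-oxo-1,3-oxazolidin-3-yl)-8-oxabicyclo[3.2.1]octan-3-one | O=C2C(=C)[C@@H]1C[C@H](Cl)[C@](C)([C@@H]2N3CCOC3=O)O1 | intermediate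
17 | 3-[(1S,2S,5S,7S)-7-chloro-1,4-dimethyl-3-(triethylsilyloxy)-8-oxabicyclo[3.2.1]oct-3-en-2-yl]-1,3-oxazolidin-2-one | CC[Si](CC)(CC)OC2=C(C)[C@@H]1C[C@H](Cl)[C@](C)([C@@H]2N3CCOC3=O)O1 | intermediate (not isolated)
18 | (1S,2S,4S,5S,7S)-4-bromo-7-chloro-1,4-dimethyl-2-(2-oxo-1,3-oxazolidin-3-yl)-8-oxabicyclo[3.2.1]octan-3-one (bromine axial, on the face of the oxygen bridge) | O=C2[C@@](C)(Br)[C@@H]1C[C@H](Cl)[C@](C)([C@@H]2N3CCOC3=O)O1 | intermediate
19 | (1S,2R,5S,6S,8S)-5-bromo-8-chloro-1,5-dimethyl-2-(2-oxo-1,3-oxazolidin-3-yl)-3,9-dioxabicyclo[4.2.1]nonan-4-one | O=C2[C@@](C)(Br)[C@@H]1C[C@H](Cl)[C@](C)([C@H](N3CCOC3=O)O2)O1 | intermediate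
20 | methyl (2S)-2-bromo-2-[(2S,4S,5S)-4-chloro-5-formyl-5-methyloxolan-2-yl]propanoate | COC(=O)[C@@](C)(Br)[C@@H]1C[C@H](Cl)[C@](C)(C=O)O1 | intermediate (not isolated)
21 | methyl (2S)-2-bromo-2-[(2S,4S,5S)-4-chloro-5-ethynyl-5-methyloxolan-2-yl]propanoate | COC(=O)[C@@](C)(Br)[C@@H]1C[C@H](Cl)[C@](C)(C#C)O1 | intermediate
22 | (2R)-2-bromo-2-[(2S,4S,5S)-4-chloro-5-ethynyl-5-methyloxolan-2-yl]propan-1-ol | OC[C@@](C)(Br)[C@@H]1C[C@H](Cl)[C@](C)(C#C)O1 | intermediate
23 | (2R)-2-bromo-2-[(2S,4S,5S)-4-chloro-5-ethynyl-5-methyloxolan-2-yl]propyl trifluoromethanesulfonate | FC(F)(F)S(=O)(=O)OC[C@@](C)(Br)[C@@H]1C[C@H](Cl)[C@](C)(C#C)O1 | intermediate (not isolated)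
24 | (2S,3S,5S)-5-[(2S)-2-bromo-1-chloropropan-2-yl]-3-chloro-2-ethynyl-2-methyloxolane | ClC[C@@](C)(Br)[C@@H]1C[C@H](Cl)[C@](C)(C#C)O1 | intermediate
25 | [(E)-2-{(2S,3S,5S)-5-[(2S)-2-bromo-1-chloropropan-2-yl]-3-chloro-2-methyloxolan-2-yl}ethenyl]chloridobis(cyclopentadienyl)zirconium | ClC[C@@](C)(Br)[C@@H]1C[C@H](Cl)[C@](C)(/C=C/[Zr](Cl)(C2C=CC=C2)C2C=CC=C2)O1 | intermediate (not isolated)
26 | (2S,3S,5S)-5-[(2S)-2-bromo-1-chloropropan-2-yl]-2-[(E)-2-bromoethenyl]-3-chloro-2-methyloxolane | C[C@@](Br)(CCl)[C@@H]1C[C@H](Cl)[C@](C)(/C=C/Br)O1 | target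

Total step count: 13.
Longest linear sequence: 11 steps (steps 1, 2 and 5–13; the allenamide branch, steps 3, 4 and 5–13, is equally long).

Steps most likely to fail

1. Step 5. The chlorine makes the furan a poorer partner than the furans this cycloaddition is known for, so capture of the copper-bound oxyallyl cation may be slow and the ligand may discriminate the two faces incompletely, giving the adduct in low enantiomeric purity. The fallback replaces catalyst control by auxiliary control. It sets out from propargyl bromide 7 and furan 5 and returns at aldehyde ester 20.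
 - Commercial enantiopure 4-phenyl-1,3-oxazolidin-2-one is N-propargylated (NaH, 7) to the propargyl carbamate F1 and isomerised (KOt-Bu, catalytic) to the chiral allenamide F2.
 - Oxidation of F2 with dimethyldioxirane beside ZnCl2 and 5 at −78 °C should give diastereomeric cycloadducts. The cycloadduct F3, with the bridgehead configuration of 14, is separated by chromatography. The auxiliary is used as the enantiomer that favours this isomer.
 - F3 is carried through the conditions of steps 6 to 9: saturated ketone F4, enone F5, silyl enol ether F6 (not isolated), bromo ketone F7 and lactone F8.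
 - The methanolysis of step 10 then releases the auxiliary and gives 20.

2. Step 12. While the C8 leaving group departs, the tertiary bromine on C7 may take part as a neighbouring group, forming a bromonium ion that chloride opens at the tertiary carbon, so that the two halogens change places. The fallback brings chlorine onto C8 without a leaving group next to bromine and adds bromine last. It sets out from triflate 23 and returns at 24, at the price of weaker control over C7.
 - NaI in acetone should displace the triflate to the iodide F9 (not isolated), which loses its vicinal halogens under iodide to give the isopropenyl oxolane F10.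
 - Ene-type allylic chlorination of F10 with hypochlorous acid (Ca(OCl)2, CO2, CH2Cl2–H2O, 0 °C) should give the allylic chloride F11.
 - Markovnikov addition of HBr to F11 (CH2Cl2, −78 °C) should give 24 together with its C7 epimer F12. C7 is then set only by the bias of the neighbouring ring centre, and the epimers are separated by chromatography.

3. Step 9. The carbonyl of 18 is flanked by a fully substituted and a tertiary carbon, so addition of the peracid and rearrangement of the bromine-deactivated adduct may be slow enough for acid to degrade the acyloxy aminal as it forms. The fallback moves the oxygen insertion to the unhindered ketone and does the C7 chemistry on the lactone. It sets out from 15 and returns at 19.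
 - Baeyer–Villiger oxidation of 15 (mCPBA, NaHCO3, CH2Cl2) should give the lactone F13 by migration of the nitrogen-bearing carbon.
 - The lithium enolate of F13 (LiN(i-Pr)2, THF, −78 °C) is aminomethylated with Eschenmoser's salt to the Mannich base F14.
 - N-Methylation of F14 with MeI gives the methiodide F15, which eliminates with NaHCO3 to the methylene lactone F16.
 - Conjugate reduction of F16 with LiBH(s-Bu)3 at −78 °C and trapping of the enolate with NBS on the face of the oxygen bridge should give 19.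

Further compounds
F1 | step 5 | 4-phenyl-3-(prop-2-yn-1-yl)-1,3-oxazolidin-2-one (one enantiomer; auxiliary drawn without its configuration in F1–F8) | C#CCN1C(c2ccccc2)COC1=O
F2 | step 5 | 4-phenyl-3-(propa-1,2-dien-1-yl)-1,3-oxazolidin-2-one | C=C=CN1C(c2ccccc2)COC1=O
F3 | step 5 | (1S,2S,5R)-7-chloro-1-methyl-2-(2-oxo-4-phenyl-1,3-oxazolidin-3-yl)-8-oxabicyclo[3.2.1]oct-6-en-3-one | O=C2C[C@@H]1C=C(Cl)[C@](C)([C@@H]2N3C(c4ccccc4)COC3=O)O1
F4 | step 5 | (1S,2S,5R,7S)-7-chloro-1-methyl-2-(2-oxo-4-phenyl-1,3-oxazolidin-3-yl)-8-oxabicyclo[3.2.1]octan-3-one | O=C2C[C@@H]1C[C@H](Cl)[C@](C)([C@@H]2N3C(c4ccccc4)COC3=O)O1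
F5 | step 5 | (1S,2S,5S,7S)-7-chloro-1-methyl-4-methylidene-2-(2-oxo-4-phenyl-1,3-oxazolidin-3-yl)-8-oxabicyclo[3.2.1]octan-3-one | O=C2C(=C)[C@@H]1C[C@H](Cl)[C@](C)([C@@H]2N3C(c4ccccc4)COC3=O)O1
F6 | step 5 | 3-[(1S,2S,5S,7S)-7-chloro-1,4-dimethyl-3-(triethylsilyloxy)-8-oxabicyclo[3.2.1]oct-3-en-2-yl]-4-phenyl-1,3-oxazolidin-2-one | CC[Si](CC)(CC)OC2=C(C)[C@@H]1C[C@H](Cl)[C@](C)([C@@H]2N3C(c4ccccc4)COC3=O)O1
F7 | step 5 | (1S,2S,4S,5S,7S)-4-bromo-7-chloro-1,4-dimethyl-2-(2-oxo-4-phenyl-1,3-oxazolidin-3-yl)-8-oxabicyclo[3.2.1]octan-3-one | O=C2[C@@](C)(Br)[C@@H]1C[C@H](Cl)[C@](C)([C@@H]2N3C(c4ccccc4)COC3=O)O1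
F8 | step 5 | (1S,2R,5S,6S,8S)-5-bromo-8-chloro-1,5-dimethyl-2-(2-oxo-4-phenyl-1,3-oxazolidin-3-yl)-3,9-dioxabicyclo[4.2.1]nonan-4-one | O=C2[C@@](C)(Br)[C@@H]1C[C@H](Cl)[C@](C)([C@H](N3C(c4ccccc4)COC3=O)O2)O1
F9 | step 12 | (2S,3S,5S)-5-[(2S)-2-bromo-1-iodopropan-2-yl]-3-chloro-2-ethynyl-2-methyloxolane | IC[C@@](C)(Br)[C@@H]1C[C@H](Cl)[C@](C)(C#C)O1
F10 | step 12 | (2S,3S,5S)-3-chloro-2-ethynyl-2-methyl-5-(prop-1-en-2-yl)oxolane | CC(=C)[C@@H]1C[C@H](Cl)[C@](C)(C#C)O1
F11 | step 12 | (2S,3S,5S)-3-chloro-5-(3-chloroprop-1-en-2-yl)-2-ethynyl-2-methyloxolane | ClCC(=C)[C@@H]1C[C@H](Cl)[C@](C)(C#C)O1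
F12 | step 12 | (2S,3S,5S)-5-[(2R)-2-bromo-1-chloropropan-2-yl]-3-chloro-2-ethynyl-2-methyloxolane | ClC[C@](C)(Br)[C@@H]1C[C@H](Cl)[C@](C)(C#C)O1
F13 | step 9 | (1S,2R,6R,8S)-8-chloro-1-methyl-2-(2-oxo-1,3-oxazolidin-3-yl)-3,9-dioxabicyclo[4.2.1]nonan-4-one | O=C2C[C@@H]1C[C@H](Cl)[C@](C)([C@H](N3CCOC3=O)O2)O1
F14 | step 9 | (1S,2R,5S,6S,8S)-8-chloro-5-[(dimethylamino)methyl]-1-methyl-2-(2-oxo-1,3-oxazolidin-3-yl)-3,9-dioxabicyclo[4.2.1]nonan-4-one | O=C2[C@@H](CN(C)C)[C@@H]1C[C@H](Cl)[C@](C)([C@H](N3CCOC3=O)O2)O1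
F15 | step 9 | {[(1S,2R,5S,6S,8S)-8-chloro-1-methyl-4-oxo-2-(2-oxo-1,3-oxazolidin-3-yl)-3,9-dioxabicyclo[4.2.1]nonan-5-yl]methyl}trimethylammonium iodide | O=C2[C@@H](C[N+](C)(C)C)[C@@H]1C[C@H](Cl)[C@](C)([C@H](N3CCOC3=O)O2)O1.[I-]
F16 | step 9 | (1S,2R,6S,8S)-8-chloro-1-methyl-5-methylidene-2-(2-oxo-1,3-oxazolidin-3-yl)-3,9-dioxabicyclo[4.2.1]nonan-4-one | O=C2C(=C)[C@@H]1C[C@H](Cl)[C@](C)([C@H](N3CCOC3=O)O2)O1
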